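**Retrosynthetic overview**
- Sikokianin A 14 is traced back through its pentabenzyl ether 13 to the flat 3,3''-biflavone 12. Syn addition of H2 across C2=C3 and C2''=C3'' is kept for the end and sets all four stereocentres.
- The plan rests on rings A and A'' (C4a, C5, C6, C7, C8, C8a and the doubly primed set). Each is a benzene ring with oxygen on C5, C7 and C8a and the acyl carbon C4 on C4a, that is an acylphloroglucinol, the Claisen-folded form of a 3,5,7-triketo chain.
- Both rings are opened at C4a–C5 and C4a''–C5''. Biflavone 11 goes back to the bis(methyl 3-oxobutanoate) 10 of a 3,3'-bi(4-pyranone), in which each pyranone is the later ring C (its C5 the later C4a) and holds the C2, C4 and C8a oxygens in masked form.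
- 10 is grown from the 6,6'-dimethylbipyranone 6 (lateral carboxylation, then malonate homologation). 6 comes from the 1,4-diaryl-1,4-diketone 4 by twofold C-acylation with but-2-ynoyl chloride and 6-endo-dig closure, and 4 from a Stetter union of 1 and 2, whose CH2–CH2 unit is the later C3–C3'' bond.
- Ring order: rings B and B'' are bought; rings C and C'' close together in step 2; rings A and A'' close together in step 5; both heterocycles are saturated in step 7.

Key step: step 5

Remark: the target SMILES is read as (2S,3S,2''S,3''S). With O1 > C1' > C3 at C2 and C4 > C2 > C3'' at C3, H2/H3 and H2''/H3'' are cis, which is what syn hydrogenation of a biflavone delivers.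
Assumption: the sense of induction of the catalyst from Ru(cod)(2-methylallyl)2 and (R,R)-SINpEt·HBF4 on substrate 12 is not known in advance. The (R,R) ligand is written, and the (S,S) ligand is used instead if a trial run shows the opposite sense.
Remark: compounds 6 to 12 have a hindered C3–C3' axis and are carried as the racemic or interconverting mixture of rotamers; the axis disappears in step 7.
Remark: both halves are built up in parallel. Steps 2, 3 and 4 each deliver two identical units to one molecule of substrate (two but-2-ynoyl groups, two CO2, two CH2CO2Me groups) and step 6 delivers four benzyl groups. These units come from reagents used in excess, named on the reagent lines.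

**Route**

Step 1
Reactants: 1 3-(dimethylamino)-1-(4-methoxyphenyl)propan-1-one hydrochloride; 2 4-(benzyloxy)benzaldehyde
Product: 4 1-[4-(benzyloxy)phenyl]-4-(4-methoxyphenyl)butane-1,4-dione, via 1-(4-methoxyphenyl)prop-2-en-1-one 3 (not isolated)
Conditions: 3-ethyl-5-(2-hydroxyethyl)-4-methylthiazolium bromide (20 mol%), Et3N (1.5 equiv), DMF, 80 °C
Reagents that add atoms: none
Why: Stetter reaction, in which Et3N frees the aryl vinyl ketone 3 from the Mannich salt and the thiazolylidene-bound acyl anion equivalent of aldehyde 2 adds to it in a conjugate sense, so that the two different aryl ketones sit at the ends of the future C3–C3'' ethane unit from the outset.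

Step 2
Reactants: 4 1-[4-(benzyloxy)phenyl]-4-(4-methoxyphenyl)butane-1,4-dione
Product: 6 2-[4-(benzyloxy)phenyl]-2'-(4-methoxyphenyl)-6,6'-dimethyl-4H,4'H-[3,3'-bipyran]-4,4'-dione, via bis(but-2-ynoyl) tetraketone 5 (not isolated)
Conditions: a) but-2-ynoic acid (3 equiv), (COCl)2 (3 equiv), cat. DMF, CH2Cl2, 0 °C to rt, volatiles removed; b) 4 (1 equiv), MgBr2·OEt2 (6 equiv), i-Pr2NEt (7 equiv), the acid chloride from a), CH2Cl2, 0 °C to rt, aq. NH4Cl; c) DBU (0.3 equiv), MeCN, rt
Reagents that add atoms: but-2-ynoic acid, CC#CC(=O)O; but-2-ynoyl chloride made from it in the flask, CC#CC(=O)Cl (two but-2-ynoyl units enter the product)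
Why: C-acylation by soft enolisation (MgBr2·OEt2 and a hindered amine) should acylate each of the two aryl ketone α-carbons with one molecule of the acid chloride, and each aroyl enol oxygen then adds 6-endo-dig to the ynone β-carbon (oxa-Michael closure) to give the 4-pyranone under base, which avoids the acid that would turn the 1,4-diaryl diketone into a furan.

Step 3
Reactants: 6 2-[4-(benzyloxy)phenyl]-2'-(4-methoxyphenyl)-6,6'-dimethyl-4H,4'H-[3,3'-bipyran]-4,4'-dione
Product: 8 2,2'-{2-[4-(benzyloxy)phenyl]-2'-(4-methoxyphenyl)-4,4'-dioxo-4H,4'H-[3,3'-bipyran]-6,6'-diyl}diacetic acid, via dilithium bis(dienolate) 7 (not isolated)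
Conditions: LiN(SiMe3)2 (2.5 equiv), THF, −78 °C; transfer into CO2-saturated THF, −78 °C; cold 1 M HCl to pH 2–3; used at once
Reagents that add atoms: carbon dioxide, O=C=O (two molecules enter the product)
Why: Lateral (vinylogous) deprotonation of the 6-methyl groups of 4-pyranones is established, and the exocyclic carbon of each dienolate should be carboxylated by CO2, with inverse addition keeping the product carboxylate from quenching unreacted anion.

Step 4
Reactants: 8 2,2'-{2-[4-(benzyloxy)phenyl]-2'-(4-methoxyphenyl)-4,4'-dioxo-4H,4'H-[3,3'-bipyran]-6,6'-diyl}diacetic acid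
Product: 10 dimethyl 4,4'-{2-[4-(benzyloxy)phenyl]-2'-(4-methoxyphenyl)-4,4'-dioxo-4H,4'H-[3,3'-bipyran]-6,6'-diyl}bis(3-oxobutanoate), via bis(acyl imidazolide) 9 (not isolated)
Conditions: a) 8, CDI (2.3 equiv), THF, rt; b) potassium methyl malonate (4 equiv), MgCl2 (2 equiv), Et3N (4 equiv), MeCN, rt, 2 h, then the solution from a), rt to 40 °C; 1 M HCl work-up
Reagents that add atoms: potassium methyl malonate, COC(=O)CC(=O)[O-].[K+]; magnesium bis(methyl malonate) made from it in the flask, COC(=O)CC(=O)[O-].COC(=O)CC(=O)[O-].[Mg+2] (two CH2CO2Me units enter the product)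
Why: Masamune–Brooks homologation, in which the magnesium malonate half-ester enolate is C-acylated by each of the two acyl imidazolide groups and each adduct loses CO2 on acidification, giving the bis(β-keto ester) under nearly neutral conditions that spare the pyranones.

Step 5
Reactants: 10 dimethyl 4,4'-{2-[4-(benzyloxy)phenyl]-2'-(4-methoxyphenyl)-4,4'-dioxo-4H,4'H-[3,3'-bipyran]-6,6'-diyl}bis(3-oxobutanoate)
Product: 11 4'''-(benzyloxy)-5,5'',7,7''-tetrahydroxy-4'-methoxy-3,3''-biflavone
Conditions: Mg(OMe)2 (8 equiv), MeOH/THF 2:1 (0.01 M), 65 °C, argon; then 1 M HCl, 0 °C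
Reagents that add atoms: none
Why: Proposed new method: methoxide removes a proton from the side-chain CH2 on pyranone C6 to give a 6-alkylidene-pyran-4-olate whose α-carbon is pyranone C5 (the future C4a); this carbon adds to the methyl ester through a magnesium-bridged six-membered transition state, methoxide leaves, and enolisation of the resulting cyclohexenetrione gives the 5,7-dihydroxybenzene ring, once on each half. The closest known reactions are the Claisen cyclisation of 3,5,7-triketo esters to acylphloroglucinols with Mg(OMe)2 or KOH and the base-induced aromatisation of pyrone-masked polyketides; a Claisen closure onto C5 of an intact 4-pyranone has not been shown. Rings A and A'' each close in the 6-(enolexo)-exo-trig mode, and the only other carbon nucleophile of the chain, the exocyclic carbon, would have to form a four-membered ring. No stereocentre is formed. The step needs Claisen acylation in preference to aldol folding and furan formation: the carbonyls that would serve those paths are held as the enol ether and vinylogous ester of the pyranone (an aldol onto pyranone C4 could only give a bridged adduct that cannot aromatise), and anhydrous Mg(OMe)2 avoids the hydroxide that would open the pyranone. Aromatisation and magnesium chelation of the 5-oxido-4-keto unit should make each closure irreversible.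

Step 6
Reactants: 11 4'''-(benzyloxy)-5,5'',7,7''-tetrahydroxy-4'-methoxy-3,3''-biflavone
Product: 12 4''',5,5'',7,7''-pentakis(benzyloxy)-4'-methoxy-3,3''-biflavone
Conditions: BnBr (6 equiv), K2CO3 (8 equiv), DMF, 70 °C
Reagents that add atoms: benzyl bromide, BrCc1ccccc1 (four benzyl groups enter the product)
Why: Williamson etherification, with excess reagent and heat for the chelated 5- and 5''-hydroxyls, caps all four phenols so that no acidic proton can quench the carbene catalyst of step 7.

Step 7
Reactants: 12 4''',5,5'',7,7''-pentakis(benzyloxy)-4'-methoxy-3,3''-biflavone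
Product: 13 (2S,3S,2''S,3''S)-4''',5,5'',7,7''-pentakis(benzyloxy)-4'-methoxy-3,3''-biflavanone (2,3-cis and 2'',3''-cis)
Conditions: Ru(cod)(2-methylallyl)2 (10 mol%), (R,R)-SINpEt·HBF4 [1,3-bis((1R)-1-(naphthalen-1-yl)ethyl)-4,5-dihydroimidazolium tetrafluoroborate] (20 mol%), KOt-Bu (18 mol%), pre-formed in n-hexane at 70 °C; 12, toluene, H2 (100 bar), 40 °C; stopped at the diketone stage
Reagents that add atoms: none
Why: Proposed new method: asymmetric hydrogenation with this catalyst is known for the trisubstituted C2=C3 bond of flavones and chromones (the closest reaction type) but not for a tetrasubstituted 3-(flavon-3-yl)flavone; syn delivery of H2 from the chiral ligand sphere on ruthenium to the face of each pyranone ring from which O1, C2, C3 and C4 run clockwise should place H2/H3 and H2''/H3'' cis and give S at all four centres under catalyst control, and two independent events of the same sense raise the enantiomeric purity of the homochiral isomer at the cost of a separable diastereomer.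

Step 8
Reactants: 13 (2S,3S,2''S,3''S)-4''',5,5'',7,7''-pentakis(benzyloxy)-4'-methoxy-3,3''-biflavanone
Product: 14 sikokianin A
Conditions: H2 (1 atm), Pd/C (10 wt%), EtOAc/MeOH 1:1, rt
Reagents that add atoms: none
Why: Hydrogenolysis of the five benzyl ethers under neutral conditions should leave the methyl ether and the epimerisable cis C3 and C3'' centres next to the ketones untouched.

**Compound list**
1 | 3-(dimethylamino)-1-(4-methoxyphenyl)propan-1-one hydrochloride | COc1ccc(cc1)C(=O)CCN(C)C.Cl | starting material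
2 | 4-(benzyloxy)benzaldehyde | O=Cc1ccc(OCc2ccccc2)cc1 | starting material
3 | 1-(4-methoxyphenyl)prop-2-en-1-one | COc1ccc(cc1)C(=O)C=C | intermediate
4 | 1-[4-(benzyloxy)phenyl]-4-(4-methoxyphenyl)butane-1,4-dione | COc1ccc(cc1)C(=O)CCC(=O)c1ccc(OCc2ccccc2)cc1 | intermediate
5 | 1-[4-(benzyloxy)phenyl]-2,3-bis(but-2-ynoyl)-4-(4-methoxyphenyl)butane-1,4-dione (mixture of diastereomers and enol forms) | COc1ccc(cc1)C(=O)C(C(=O)C#CC)C(C(=O)C#CC)C(=O)c1ccc(OCc2ccccc2)cc1 | intermediate
6 | 2-[4-(benzyloxy)phenyl]-2'-(4-methoxyphenyl)-6,6'-dimethyl-4H,4'H-[3,3'-bipyran]-4,4'-dione | COc1ccc(cc1)C1=C(C(=O)C=C(C)O1)C1=C(OC(C)=CC1=O)c1ccc(OCc2ccccc2)cc1 | intermediate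
7 | dilithium 2-[4-(benzyloxy)phenyl]-2'-(4-methoxyphenyl)-6,6'-dimethylidene-6H,6'H-[3,3'-bipyran]-4,4'-diolate | COc1ccc(cc1)C1=C(C(O[Li])=CC(=C)O1)C1=C(OC(=C)C=C1O[Li])c1ccc(OCc2ccccc2)cc1 | intermediate
8 | 2,2'-{2-[4-(benzyloxy)phenyl]-2'-(4-methoxyphenyl)-4,4'-dioxo-4H,4'H-[3,3'-bipyran]-6,6'-diyl}diacetic acid | COc1ccc(cc1)C1=C(C(=O)C=C(CC(=O)O)O1)C1=C(OC(CC(=O)O)=CC1=O)c1ccc(OCc2ccccc2)cc1 | intermediate
9 | bis(acyl imidazolide) of 8: 6,6'-bis[2-(imidazol-1-yl)-2-oxoethyl]-2-[4-(benzyloxy)phenyl]-2'-(4-methoxyphenyl)-4H,4'H-[3,3'-bipyran]-4,4'-dione | COc1ccc(cc1)C1=C(C(=O)C=C(CC(=O)n2ccnc2)O1)C1=C(OC(CC(=O)n2ccnc2)=CC1=O)c1ccc(OCc2ccccc2)cc1 | intermediate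
10 | dimethyl 4,4'-{2-[4-(benzyloxy)phenyl]-2'-(4-methoxyphenyl)-4,4'-dioxo-4H,4'H-[3,3'-bipyran]-6,6'-diyl}bis(3-oxobutanoate) | COC(=O)CC(=O)CC1=CC(=O)C(=C(O1)c1ccc(OC)cc1)C1=C(OC(CC(=O)CC(=O)OC)=CC1=O)c1ccc(OCc2ccccc2)cc1 | intermediate
11 | 4'''-(benzyloxy)-5,5'',7,7''-tetrahydroxy-4'-methoxy-3,3''-biflavone | COc1ccc(cc1)C1=C(C(=O)c2c(O)cc(O)cc2O1)C1=C(Oc2cc(O)cc(O)c2C1=O)c1ccc(OCc2ccccc2)cc1 | intermediate
12 | 4''',5,5'',7,7''-pentakis(benzyloxy)-4'-methoxy-3,3''-biflavone | COc1ccc(cc1)C1=C(C(=O)c2c(OCc3ccccc3)cc(OCc3ccccc3)cc2O1)C1=C(Oc2cc(OCc3ccccc3)cc(OCc3ccccc3)c2C1=O)c1ccc(OCc2ccccc2)cc1 | intermediate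
13 | (2S,3S)-5,7-bis(benzyloxy)-3-{(2S,3S)-5,7-bis(benzyloxy)-2-[4-(benzyloxy)phenyl]-4-oxo-3,4-dihydro-2H-chromen-3-yl}-2-(4-methoxyphenyl)-2,3-dihydro-4H-chromen-4-one | COc1ccc([C@H]2Oc3cc(OCc4ccccc4)cc(OCc4ccccc4)c3C(=O)[C@H]2[C@@H]2C(=O)c3c(OCc4ccccc4)cc(OCc4ccccc4)cc3O[C@@H]2c2ccc(OCc3ccccc3)cc2)cc1 | intermediate
14 | sikokianin A, (2S,3S)-3-[(2S,3S)-5,7-dihydroxy-2-(4-hydroxyphenyl)-4-oxo-3,4-dihydro-2H-chromen-3-yl]-5,7-dihydroxy-2-(4-methoxyphenyl)-2,3-dihydro-4H-chromen-4-one | COc1ccc([C@H]2Oc3cc(O)cc(O)c3C(=O)[C@H]2[C@@H]2C(=O)c3c(O)cc(O)cc3O[C@@H]2c2ccc(O)cc2)cc1 | target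

**Step count and risks**
Total step count: 8. Longest linear sequence: 8 steps (from 1 or 2 to 14).

Steps most likely to fail:

1. Step 5 (Proposed new method).
   - What may go wrong: deprotonation may rest on the β-keto ester carbon, so that pyranone C5 never engages the ester. Methoxide may open a pyranone ring, after which the freed chain can fold by aldol condensation or lactonise. The second closure may lag behind the first.
   - Fallback (known reaction types; rings A and A'' are brought in as preformed arenes): it sets out from diketone 4. The soft-enolisation acylation of step 2 is run with 2,4,6-trifluorobenzoyl chloride (2.5 equiv, MgBr2·OEt2, i-Pr2NEt, CH2Cl2) to give 1-[4-(benzyloxy)phenyl]-4-(4-methoxyphenyl)-2,3-bis(2,4,6-trifluorobenzoyl)butane-1,4-dione F1. K2CO3 in DMF at 80 °C closes both heterocycles by intramolecular SNAr of each aroyl enolate oxygen on an ortho C–F bond and gives 4'''-(benzyloxy)-5,5'',7,7''-tetrafluoro-4'-methoxy-3,3''-biflavone F2. BnOH/NaH in DMF then replaces the four fluorides, each ortho or para to a C4 carbonyl, by benzyloxy groups and gives 12, where the route is rejoined before step 7.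

2. Step 7 (Proposed new method).
   - What may go wrong: the crowded tetrasubstituted double bonds may not bind to the catalyst. Facial selectivity in the second reduction may be eroded by the stereocentres already set or by a mismatched rotamer about the C3–C3'' axis. The C4 carbonyls may be reduced further. The cis C3 centres may epimerise if alkoxide survives catalyst formation.
   - Fallback (known reaction types; resolution in place of catalyst control): it sets out from 12. Hydrogenation over Pd/C (H2, 5 bar, THF/MeOH, rt) removes the benzyl groups and adds H2 syn to both C2=C3 bonds without facial bias. This gives 14 together with its enantiomer (2R,3R,2''R,3''R)-sikokianin A F3 and the other cis,cis pair, the (2S,3S,2''R,3''R)-isomer of 14 F4 and the (2R,3R,2''S,3''S)-isomer of 14 F5. The diastereomeric pairs are separated by chromatography and 14 is parted from F3 by preparative HPLC on a chiral stationary phase. This reaches target 14 directly and makes step 8 unnecessary.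

3. Step 2.
   - What may go wrong: O-acylation of the enolate; a sluggish second acylation next to the first acyl group; addition of halide or amine to the ynone; acid-induced Paal–Knorr closure of the 1,4-diketone during work-up.
   - Fallback (C–C bond formation by aldol addition in place of acylation): it sets out from 4. The bis-enolate formed with LiN(SiMe3)2 (2.2 equiv, THF, −78 °C) is added to but-2-ynal (2.5 equiv) to give 1-[4-(benzyloxy)phenyl]-2,3-bis(1-hydroxybut-2-yn-1-yl)-4-(4-methoxyphenyl)butane-1,4-dione F6 as a mixture of diastereomers. Dess–Martin periodinane (NaHCO3, CH2Cl2) oxidises both carbinols and so arrives at tetraketone 5, which is closed to 6 with DBU as in step 2.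

**Further compounds**
F1 | step 5 | 1-[4-(benzyloxy)phenyl]-4-(4-methoxyphenyl)-2,3-bis(2,4,6-trifluorobenzoyl)butane-1,4-dione | COc1ccc(cc1)C(=O)C(C(=O)c1c(F)cc(F)cc1F)C(C(=O)c1c(F)cc(F)cc1F)C(=O)c1ccc(OCc2ccccc2)cc1
F2 | step 5 | 4'''-(benzyloxy)-5,5'',7,7''-tetrafluoro-4'-methoxy-3,3''-biflavone | COc1ccc(cc1)C1=C(C(=O)c2c(F)cc(F)cc2O1)C1=C(Oc2cc(F)cc(F)c2C1=O)c1ccc(OCc2ccccc2)cc1
F3 | step 7 | (2R,3R,2''R,3''R)-sikokianin A (enantiomer of 14) | COc1ccc([C@@H]2Oc3cc(O)cc(O)c3C(=O)[C@@H]2[C@H]2C(=O)c3c(O)cc(O)cc3O[C@H]2c2ccc(O)cc2)cc1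
F4 | step 7 | (2S,3S,2''R,3''R)-isomer of 14 | COc1ccc([C@H]2Oc3cc(O)cc(O)c3C(=O)[C@H]2[C@H]2C(=O)c3c(O)cc(O)cc3O[C@H]2c2ccc(O)cc2)cc1
F5 | step 7 | (2R,3R,2''S,3''S)-isomer of 14 | COc1ccc([C@@H]2Oc3cc(O)cc(O)c3C(=O)[C@@H]2[C@@H]2C(=O)c3c(O)cc(O)cc3O[C@@H]2c2ccc(O)cc2)cc1
F6 | step 2 | 1-[4-(benzyloxy)phenyl]-2,3-bis(1-hydroxybut-2-yn-1-yl)-4-(4-methoxyphenyl)butane-1,4-dione (mixture of diastereomers) | COc1ccc(cc1)C(=O)C(C(O)C#CC)C(C(O)C#CC)C(=O)c1ccc(OCc2ccccc2)cc1
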